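## Retrosynthetic overview

1. Target ⇐ removal of five O-benzyl groups ⇐ C4–C(alkene) bond made by carboxylate-directed C–H olefination of a dihydrobenzofuran-3-carboxylic acid with the acrylate of (R)-danshensu methyl ester (chiral pool).
2. Dihydrobenzofuran acid ⇐ ester hydrolysis ⇐ key step: PhI(OAc)2 ring contraction of a (2S)-flavanone. Ring A shifts from C4 to C3 of an α-iodanyl ketal (an enolonium equivalent), giving the C3–C3a bond and the trans C2/C3 pair in one operation.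
3. (2S)-Flavanone ⇐ Pd-catalysed asymmetric 1,4-addition of the ring B boronic acid to 8-(benzyloxy)chromone (sets C2).
4. Chromone ⇐ 2',3'-dihydroxyacetophenone (mono-benzylation, enaminone cyclisation).
5. Ring order: ring A is bought; the pyranone ring is built on it; ring B is attached; the six-membered oxygen ring is contracted to the dihydrofuran; ring C arrives last with the danshensu side chain.

Assumption: in step 3 the (R)-enantiomer of the pyridine-oxazoline ligand is taken to give the (2S)-flavanone, by analogy with the (S)-ligand/(R)-ketone pairing known for cyclic enones; if the sense proves opposite, the antipodal ligand is used.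

## Route

Step 1
Reactants: 1 2',3'-dihydroxyacetophenone
Product: 2 1-[3-(benzyloxy)-2-hydroxyphenyl]ethan-1-one
Conditions: NaH (2.1 equiv), DMSO, rt; then BnBr (1.0 equiv), rt; aq HCl work-up
Reagents that add atoms: benzyl bromide, BrCc1ccccc1
Why: Williamson etherification of the catecholate dianion, in which the non-chelated 3'-phenoxide is the less stabilised and more nucleophilic oxygen, so one equivalent of BnBr goes to O-3' and the ketone-chelated 2'-OH stays free.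

Step 2
Reactants: 2 1-[3-(benzyloxy)-2-hydroxyphenyl]ethan-1-one
Product: 4 8-(benzyloxy)-4H-chromen-4-one, via enaminone 3 (not isolated)
Conditions: Me2NCH(OMe)2, toluene, 100 °C; then conc. HCl, CH2Cl2, rt
Reagents that add atoms: N,N-dimethylformamide dimethyl acetal, COC(OC)N(C)C
Why: Enaminone formation with the amide acetal, then acid-promoted conjugate addition of the 2'-OH with loss of Me2NH (enaminone route to chromones), closes the pyranone ring; no stereocentre is involved.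

Step 3
Reactants: 4 8-(benzyloxy)-4H-chromen-4-one; 5 [3,4-bis(benzyloxy)phenyl]boronic acid
Product: 6 (2S)-8-(benzyloxy)-2-[3,4-bis(benzyloxy)phenyl]-2,3-dihydro-4H-chromen-4-one
Conditions: Pd(OCOCF3)2 (5 mol %), (R)-4-tert-butyl-2-(pyridin-2-yl)-4,5-dihydrooxazole ((R)-t-BuPyOX, 6 mol %), NH4PF6 (30 mol %), H2O (5 equiv), ClCH2CH2Cl, 60 °C
Reagents that add atoms: none
Why: Pd-catalysed asymmetric conjugate (1,4-) addition of an arylboronic acid to a chromone (Hayashi–Miyaura type, cationic divalent palladium–pyridine-oxazoline catalyst), in which the ligand shields one face of the enone so aryl transfer sets C2 as S and water protonates the palladium enolate.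

Step 4
Reactants: 6 (2S)-8-(benzyloxy)-2-[3,4-bis(benzyloxy)phenyl]-2,3-dihydro-4H-chromen-4-one
Product: 8 methyl (2S,3S)-7-(benzyloxy)-2-[3,4-bis(benzyloxy)phenyl]-2,3-dihydro-1-benzofuran-3-carboxylate, via enol ether 7 (not isolated)
Conditions: PhI(OAc)2 (1.2 equiv), HC(OMe)3, H2SO4 (cat.), rt; aqueous work-up
Reagents that add atoms: trimethyl orthoformate, COC(OC)OC; water, O
Why: Trivalent-iodine oxidative ring contraction of a flavanone (1,2-aryl shift, semipinacol type), in which PhI(OAc)2 attacks enol ether 7 at C3 anti to the C2 aryl group to give an α-λ3-iodanyl ketal that acts as an enolonium (α-carbonyl cation) equivalent, and ring A then migrates from C4 to C3 anti to the departing PhI, so the C3–C3a bond joins two carbons that are both nucleophilic by nature (enol α-carbon and phenol-ether ortho carbon), C3 is set as S trans to the untouched C2, and the former C4 ends as the methyl ester.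

Step 5
Reactants: 8 methyl (2S,3S)-7-(benzyloxy)-2-[3,4-bis(benzyloxy)phenyl]-2,3-dihydro-1-benzofuran-3-carboxylate
Product: 9 (2S,3S)-7-(benzyloxy)-2-[3,4-bis(benzyloxy)phenyl]-2,3-dihydro-1-benzofuran-3-carboxylic acid
Conditions: Me3SnOH (5 equiv), ClCH2CH2Cl, 80 °C; aq HCl work-up
Reagents that add atoms: trimethyltin hydroxide, C[Sn](C)(C)O
Why: Near-neutral ester hydrolysis with Me3SnOH (acyl substitution) frees the C3 acid without enolising C3 or opening the ring by retro-oxa-Michael reaction, so both stereocentres are kept.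

Step 6
Reactants: 10 sodium (2R)-3-(3,4-dihydroxyphenyl)-2-hydroxypropanoate
Product: 11 methyl (2R)-3-(3,4-dihydroxyphenyl)-2-hydroxypropanoate
Conditions: HCl (1.25 M in MeOH), rt
Reagents that add atoms: methanol, CO
Why: Fischer esterification of the carboxylate; the R stereocentre comes from the chiral pool and is not involved.

Step 7
Reactants: 11 methyl (2R)-3-(3,4-dihydroxyphenyl)-2-hydroxypropanoate
Product: 12 methyl (2R)-3-[3,4-bis(benzyloxy)phenyl]-2-hydroxypropanoate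
Conditions: BnBr (2.2 equiv), K2CO3, acetone, 50 °C
Reagents that add atoms: benzyl bromide, BrCc1ccccc1
Why: Williamson etherification in which K2CO3 deprotonates only the two phenols, so the secondary alcohol stays free and the stereocentre is untouched.

Step 8
Reactants: 12 methyl (2R)-3-[3,4-bis(benzyloxy)phenyl]-2-hydroxypropanoate
Product: 13 methyl (2R)-3-[3,4-bis(benzyloxy)phenyl]-2-(prop-2-enoyloxy)propanoate
Conditions: CH2=CHCOCl, Et3N, CH2Cl2, 0 °C
Reagents that add atoms: acryloyl chloride, C=CC(=O)Cl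
Why: O-acylation of the α-hydroxy ester with an acid chloride takes place at oxygen, so C2 keeps its R configuration.

Step 9
Reactants: 9 (2S,3S)-7-(benzyloxy)-2-[3,4-bis(benzyloxy)phenyl]-2,3-dihydro-1-benzofuran-3-carboxylic acid; 13 methyl (2R)-3-[3,4-bis(benzyloxy)phenyl]-2-(prop-2-enoyloxy)propanoate
Product: 14 (2S,3S)-7-(benzyloxy)-2-[3,4-bis(benzyloxy)phenyl]-4-[(1E)-3-{[(2R)-3-[3,4-bis(benzyloxy)phenyl]-1-methoxy-1-oxopropan-2-yl]oxy}-3-oxoprop-1-en-1-yl]-2,3-dihydro-1-benzofuran-3-carboxylic acid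
Conditions: Pd(OAc)2 (5 mol %), N-acetyl-L-isoleucine (10 mol %), KHCO3 (2 equiv), O2 (1 atm), t-AmOH, 85 °C; aq HCl work-up
Reagents that add atoms: none
Why: Carboxylate-directed ortho C–H olefination (oxidative Heck, Fujiwara–Moritani type) through a six-membered palladacycle delivers divalent palladium only to C4–H, insertion and β-hydride elimination give the E-cinnamate, O2 reoxidises zerovalent palladium, and the near-neutral medium leaves all three stereocentres alone.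

Step 10
Reactants: 14 (2S,3S)-7-(benzyloxy)-2-[3,4-bis(benzyloxy)phenyl]-4-[(1E)-3-{[(2R)-3-[3,4-bis(benzyloxy)phenyl]-1-methoxy-1-oxopropan-2-yl]oxy}-3-oxoprop-1-en-1-yl]-2,3-dihydro-1-benzofuran-3-carboxylic acid
Product: 15 (2S,3S)-2-(3,4-dihydroxyphenyl)-4-[(1E)-3-{[(2R)-3-(3,4-dihydroxyphenyl)-1-methoxy-1-oxopropan-2-yl]oxy}-3-oxoprop-1-en-1-yl]-7-hydroxy-2,3-dihydro-1-benzofuran-3-carboxylic acid (CNP0120702.1)
Conditions: BCl3 (1 M in CH2Cl2, 12 equiv), C6HMe5 (15 equiv), CH2Cl2, −78 °C; then MeOH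
Reagents that add atoms: none
Why: Lewis-acid debenzylation with a non-basic cation scavenger (BCl3/pentamethylbenzene) cleaves the five aryl benzyl ethers at −78 °C and traps the benzyl cations, sparing the alkene, both esters and the three stereocentres.

## Compound list

1 | 2',3'-dihydroxyacetophenone | CC(=O)c1cccc(O)c1O | starting material
2 | 1-[3-(benzyloxy)-2-hydroxyphenyl]ethan-1-one | CC(=O)c1cccc(OCc2ccccc2)c1O | intermediate
3 | (2E)-1-[3-(benzyloxy)-2-hydroxyphenyl]-3-(dimethylamino)prop-2-en-1-one | CN(C)/C=C/C(=O)c1cccc(OCc2ccccc2)c1O | intermediate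
4 | 8-(benzyloxy)-4H-chromen-4-one | O=c1ccoc2c(OCc3ccccc3)cccc12 | intermediate
5 | [3,4-bis(benzyloxy)phenyl]boronic acid | OB(O)c1ccc(OCc2ccccc2)c(OCc2ccccc2)c1 | starting material
6 | (2S)-8-(benzyloxy)-2-[3,4-bis(benzyloxy)phenyl]-2,3-dihydro-4H-chromen-4-one | O=C1C[C@@H](c2ccc(OCc3ccccc3)c(OCc3ccccc3)c2)Oc2c(OCc3ccccc3)cccc12 | intermediate
7 | (2S)-8-(benzyloxy)-2-[3,4-bis(benzyloxy)phenyl]-4-methoxy-2H-chromene | COC1=C[C@@H](c2ccc(OCc3ccccc3)c(OCc3ccccc3)c2)Oc2c(OCc3ccccc3)cccc12 | intermediate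
8 | methyl (2S,3S)-7-(benzyloxy)-2-[3,4-bis(benzyloxy)phenyl]-2,3-dihydro-1-benzofuran-3-carboxylate (2,3-trans) | c1ccc(OCc3ccccc3)c2c1[C@H](C(=O)OC)[C@@H](c1ccc(OCc3ccccc3)c(OCc3ccccc3)c1)O2 | intermediate
9 | (2S,3S)-7-(benzyloxy)-2-[3,4-bis(benzyloxy)phenyl]-2,3-dihydro-1-benzofuran-3-carboxylic acid | c1ccc(OCc3ccccc3)c2c1[C@H](C(=O)O)[C@@H](c1ccc(OCc3ccccc3)c(OCc3ccccc3)c1)O2 | intermediate
10 | sodium (2R)-3-(3,4-dihydroxyphenyl)-2-hydroxypropanoate (sodium (R)-danshensu) | [Na+].[O-]C(=O)[C@@H](Cc1ccc(O)c(O)c1)O | starting material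
11 | methyl (2R)-3-(3,4-dihydroxyphenyl)-2-hydroxypropanoate | COC(=O)[C@@H](Cc1ccc(O)c(O)c1)O | intermediate
12 | methyl (2R)-3-[3,4-bis(benzyloxy)phenyl]-2-hydroxypropanoate | COC(=O)[C@@H](Cc1ccc(OCc2ccccc2)c(OCc2ccccc2)c1)O | intermediate
13 | methyl (2R)-3-[3,4-bis(benzyloxy)phenyl]-2-(prop-2-enoyloxy)propanoate | COC(=O)[C@@H](Cc1ccc(OCc2ccccc2)c(OCc2ccccc2)c1)OC(=O)C=C | intermediate
14 | (2S,3S)-7-(benzyloxy)-2-[3,4-bis(benzyloxy)phenyl]-4-[(1E)-3-{[(2R)-3-[3,4-bis(benzyloxy)phenyl]-1-methoxy-1-oxopropan-2-yl]oxy}-3-oxoprop-1-en-1-yl]-2,3-dihydro-1-benzofuran-3-carboxylic acid | COC(=O)[C@@H](Cc1ccc(OCc2ccccc2)c(OCc2ccccc2)c1)OC(=O)/C=C/c1ccc(OCc2ccccc2)c2c1[C@H](C(=O)O)[C@@H](c1ccc(OCc3ccccc3)c(OCc3ccccc3)c1)O2 | intermediate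
15 | (2S,3S)-2-(3,4-dihydroxyphenyl)-4-[(1E)-3-{[(2R)-3-(3,4-dihydroxyphenyl)-1-methoxy-1-oxopropan-2-yl]oxy}-3-oxoprop-1-en-1-yl]-7-hydroxy-2,3-dihydro-1-benzofuran-3-carboxylic acid | COC(=O)[C@@H](Cc1ccc(O)c(O)c1)OC(=O)/C=C/c1ccc(O)c2c1[C@H](C(=O)O)[C@@H](c1ccc(O)c(O)c1)O2 | target

## Step count and risks

Total steps: 10. Longest linear sequence: 7 (steps 1, 2, 3, 4, 5, 9, 10).

The three steps most likely to fail are steps 3, 4 and 10.

Step 3 may give low conversion or low ee, because the boronic acid is electron-rich and prone to protodeboronation and the chromone carries an 8-alkoxy group. The fallback sets out from acetophenone 2 and comes back at flavanone 6. Claisen–Schmidt condensation of 2 with commercial 3,4-bis(benzyloxy)benzaldehyde (KOH, EtOH, rt) gives the 2'-hydroxychalcone (2E)-1-[3-(benzyloxy)-2-hydroxyphenyl]-3-[3,4-bis(benzyloxy)phenyl]prop-2-en-1-one F1. NaOAc in refluxing EtOH closes it by oxa-Michael addition to racemic 8-(benzyloxy)-2-[3,4-bis(benzyloxy)phenyl]-2,3-dihydro-4H-chromen-4-one F2. Kinetic resolution by asymmetric transfer hydrogenation with RuCl[(R,R)-TsDPEN](p-cymene) in HCO2H/Et3N/EtOAc reduces the (2R)-ketone to the cis alcohol (2R,4R)-8-(benzyloxy)-2-[3,4-bis(benzyloxy)phenyl]-3,4-dihydro-2H-chromen-4-ol F3. This leaves (2S)-6 unreduced, at most half of the material, in high ee.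

Step 4 may divert to the flavone (elimination from the C3 iodane) or to the isoflavone (shift of ring B), or lose ee through acid-promoted opening to the chalcone. The fallback sets out from flavanone 6 and comes back at ester 8. It keeps the α-carbonyl cation logic but separates activation from migration. α-Bromination with PhNMe3Br3 (THF, 0 °C) gives the 2,3-trans bromide (2R,3R)-8-(benzyloxy)-2-[3,4-bis(benzyloxy)phenyl]-3-bromo-2,3-dihydro-4H-chromen-4-one F4; the C2 descriptor changes only through CIP priorities. Ketalisation (HC(OMe)3, MeOH, TsOH) gives (2R,3R)-8-(benzyloxy)-2-[3,4-bis(benzyloxy)phenyl]-3-bromo-4,4-dimethoxy-3,4-dihydro-2H-chromene F5. AgBF4 in MeOH then ionises the equatorial C3–Br bond while ring A shifts anti to it (the α-halo ketal 1,2-aryl shift used for 2-arylpropanoates), and aqueous work-up gives trans ester 8.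

Step 10 may fail because BCl3 can ionise the electron-rich benzylic C2–O1 bond or the liberated benzyl cations can alkylate the catechol rings. The fallback sets out from ester 8 and hydroxy ester 11 and comes back at target 15. It switches to fluoride-labile silyl ethers before the alkene exists.

- Hydrogenolysis of 8 (H2, 1 atm, Pd/C, EtOAc) gives methyl (2S,3S)-2-(3,4-dihydroxyphenyl)-7-hydroxy-2,3-dihydro-1-benzofuran-3-carboxylate F6.
- Silylation (i-Pr3SiCl, imidazole, DMF) gives methyl (2S,3S)-7-[(triisopropylsilyl)oxy]-2-{3,4-bis[(triisopropylsilyl)oxy]phenyl}-2,3-dihydro-1-benzofuran-3-carboxylate F7.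
- Hydrolysis with Me3SnOH as in step 5 gives (2S,3S)-7-[(triisopropylsilyl)oxy]-2-{3,4-bis[(triisopropylsilyl)oxy]phenyl}-2,3-dihydro-1-benzofuran-3-carboxylic acid F8.
- In parallel, 11 is silylated on the two phenols only (i-Pr3SiCl, imidazole) to methyl (2R)-3-{3,4-bis[(triisopropylsilyl)oxy]phenyl}-2-hydroxypropanoate F9.
- Acylation as in step 8 gives methyl (2R)-3-{3,4-bis[(triisopropylsilyl)oxy]phenyl}-2-(prop-2-enoyloxy)propanoate F10.
- The olefination of step 9 joins F8 and F10 to (2S,3S)-7-[(triisopropylsilyl)oxy]-2-{3,4-bis[(triisopropylsilyl)oxy]phenyl}-4-[(1E)-3-{[(2R)-3-{3,4-bis[(triisopropylsilyl)oxy]phenyl}-1-methoxy-1-oxopropan-2-yl]oxy}-3-oxoprop-1-en-1-yl]-2,3-dihydro-1-benzofuran-3-carboxylic acid F11.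
- HF·pyridine (THF, 0 °C) removes the five silyl groups to give 15 without any Lewis acid.

## Further compounds

F1 | step 3 | (2E)-1-[3-(benzyloxy)-2-hydroxyphenyl]-3-[3,4-bis(benzyloxy)phenyl]prop-2-en-1-one | O=C(/C=C/c1ccc(OCc2ccccc2)c(OCc2ccccc2)c1)c1cccc(OCc2ccccc2)c1O
F2 | step 3 | racemic 8-(benzyloxy)-2-[3,4-bis(benzyloxy)phenyl]-2,3-dihydro-4H-chromen-4-one | O=C1CC(c2ccc(OCc3ccccc3)c(OCc3ccccc3)c2)Oc2c(OCc3ccccc3)cccc12
F3 | step 3 | (2R,4R)-8-(benzyloxy)-2-[3,4-bis(benzyloxy)phenyl]-3,4-dihydro-2H-chromen-4-ol | O[C@@H]1C[C@H](c2ccc(OCc3ccccc3)c(OCc3ccccc3)c2)Oc2c(OCc3ccccc3)cccc12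
F4 | step 4 | (2R,3R)-8-(benzyloxy)-2-[3,4-bis(benzyloxy)phenyl]-3-bromo-2,3-dihydro-4H-chromen-4-one | O=C1[C@H](Br)[C@@H](c2ccc(OCc3ccccc3)c(OCc3ccccc3)c2)Oc2c(OCc3ccccc3)cccc12
F5 | step 4 | (2R,3R)-8-(benzyloxy)-2-[3,4-bis(benzyloxy)phenyl]-3-bromo-4,4-dimethoxy-3,4-dihydro-2H-chromene | COC1(OC)[C@H](Br)[C@@H](c2ccc(OCc3ccccc3)c(OCc3ccccc3)c2)Oc2c(OCc3ccccc3)cccc12
F6 | step 10 | methyl (2S,3S)-2-(3,4-dihydroxyphenyl)-7-hydroxy-2,3-dihydro-1-benzofuran-3-carboxylate | c1ccc(O)c2c1[C@H](C(=O)OC)[C@@H](c1ccc(O)c(O)c1)O2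
F7 | step 10 | methyl (2S,3S)-7-[(triisopropylsilyl)oxy]-2-{3,4-bis[(triisopropylsilyl)oxy]phenyl}-2,3-dihydro-1-benzofuran-3-carboxylate | c1ccc(O[Si](C(C)C)(C(C)C)C(C)C)c2c1[C@H](C(=O)OC)[C@@H](c1ccc(O[Si](C(C)C)(C(C)C)C(C)C)c(O[Si](C(C)C)(C(C)C)C(C)C)c1)O2
F8 | step 10 | (2S,3S)-7-[(triisopropylsilyl)oxy]-2-{3,4-bis[(triisopropylsilyl)oxy]phenyl}-2,3-dihydro-1-benzofuran-3-carboxylic acid | c1ccc(O[Si](C(C)C)(C(C)C)C(C)C)c2c1[C@H](C(=O)O)[C@@H](c1ccc(O[Si](C(C)C)(C(C)C)C(C)C)c(O[Si](C(C)C)(C(C)C)C(C)C)c1)O2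
F9 | step 10 | methyl (2R)-3-{3,4-bis[(triisopropylsilyl)oxy]phenyl}-2-hydroxypropanoate | COC(=O)[C@@H](Cc1ccc(O[Si](C(C)C)(C(C)C)C(C)C)c(O[Si](C(C)C)(C(C)C)C(C)C)c1)O
F10 | step 10 | methyl (2R)-3-{3,4-bis[(triisopropylsilyl)oxy]phenyl}-2-(prop-2-enoyloxy)propanoate | COC(=O)[C@@H](Cc1ccc(O[Si](C(C)C)(C(C)C)C(C)C)c(O[Si](C(C)C)(C(C)C)C(C)C)c1)OC(=O)C=C
F11 | step 10 | (2S,3S)-7-[(triisopropylsilyl)oxy]-2-{3,4-bis[(triisopropylsilyl)oxy]phenyl}-4-[(1E)-3-{[(2R)-3-{3,4-bis[(triisopropylsilyl)oxy]phenyl}-1-methoxy-1-oxopropan-2-yl]oxy}-3-oxoprop-1-en-1-yl]-2,3-dihydro-1-benzofuran-3-carboxylic acid | COC(=O)[C@@H](Cc1ccc(O[Si](C(C)C)(C(C)C)C(C)C)c(O[Si](C(C)C)(C(C)C)C(C)C)c1)OC(=O)/C=C/c1ccc(O[Si](C(C)C)(C(C)C)C(C)C)c2c1[C@H](C(=O)O)[C@@H](c1ccc(O[Si](C(C)C)(C(C)C)C(C)C)c(O[Si](C(C)C)(C(C)C)C(C)C)c1)O2
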